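**Retrosynthetic overview**
- Last bonds made: C8–prenyl and C5'–prenyl, formed together by a double aromatic Claisen ([3,3]) rearrangement of the 7,4'-bis(1,1-dimethylallyl) ether, which also frees both phenols.
- Side chain: the aryl–CH2 bond comes from CuI-catalysed opening of methyl (R)-glycidate (carbinol stereocentre bought) by a ring B aryl Grignard reagent; CO2Me → CMe2OH → isopropenyl.
- The aryl metal comes from the 3'-bromide (ortho-bromination of the free 4'-phenol); the ketone is masked as the cis-flavan-4-ol during the organometallic step and restored with MnO2.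
- Rings: none is constructed; rings A, B and C, with C2 already (S), are bought intact as (2S)-liquiritigenin.

Assumption: natural (2S)-liquiritigenin of high ee, methyl (R)-glycidate and tert-butyl 2-methylbut-3-en-2-yl carbonate are purchased; the flavan-4-ol intermediates are drawn as the major 2,4-cis isomer (C4 is reoxidised later, so its epimer ratio does not matter).

**Step 1**
Reactants: 1 (2S)-liquiritigenin; 2 tert-butyl 2-methylbut-3-en-2-yl carbonate
Product: 3 (2S)-2-(4-hydroxyphenyl)-7-[(2-methylbut-3-en-2-yl)oxy]chroman-4-one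
Conditions: 2 (1.05 equiv), Pd(PPh3)4 (3 mol %), THF, 0 °C, 2 h
Reagents that add atoms: tert-butyl 2-methylbut-3-en-2-yl carbonate (2), C=CC(C)(C)OC(=O)OC(C)(C)C
Why: Decarboxylative Tsuji–Trost O-allylation in which the released tert-butoxide deprotonates the more acidic 7-OH (para to the ketone) and the phenoxide attacks the substituted terminus of the dimethyl-π-allyl palladium complex, giving the tertiary ether under neutral conditions that leave C2 untouched.

**Step 2**
Reactants: 3 (2S)-2-(4-hydroxyphenyl)-7-[(2-methylbut-3-en-2-yl)oxy]chroman-4-one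
Product: 4 (2S)-2-(3-bromo-4-hydroxyphenyl)-7-[(2-methylbut-3-en-2-yl)oxy]chroman-4-one
Conditions: NBS (1.0 equiv), i-Pr2NH (10 mol %), CH2Cl2, −20 to 0 °C
Reagents that add atoms: N-bromosuccinimide, O=C1CCC(=O)N1Br
Why: Amine-catalysed electrophilic ortho-bromination of the only free phenol (para position blocked, ring A now a less reactive aryl ether) installs the handle for the side chain.

**Step 3**
Reactants: 4 (2S)-2-(3-bromo-4-hydroxyphenyl)-7-[(2-methylbut-3-en-2-yl)oxy]chroman-4-one; 2 tert-butyl 2-methylbut-3-en-2-yl carbonate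
Product: 5 (2S)-2-{3-bromo-4-[(2-methylbut-3-en-2-yl)oxy]phenyl}-7-[(2-methylbut-3-en-2-yl)oxy]chroman-4-one
Conditions: 2 (1.5 equiv), Pd(PPh3)4 (5 mol %), THF, 0 °C to rt
Reagents that add atoms: tert-butyl 2-methylbut-3-en-2-yl carbonate (2), C=CC(C)(C)OC(=O)OC(C)(C)C
Why: Second Tsuji–Trost O-allylation, in which ionisation of the tertiary allylic carbonate is far faster than oxidative addition of the electron-rich aryl bromide to Pd(PPh3)4 at this temperature.

**Step 4**
Reactants: 5 (2S)-2-{3-bromo-4-[(2-methylbut-3-en-2-yl)oxy]phenyl}-7-[(2-methylbut-3-en-2-yl)oxy]chroman-4-one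
Product: 6 (2S,4S)-2-{3-bromo-4-[(2-methylbut-3-en-2-yl)oxy]phenyl}-7-[(2-methylbut-3-en-2-yl)oxy]chroman-4-ol
Conditions: NaBH4, MeOH/THF, 0 °C
Reagents that add atoms: none
Why: Hydride reduction masks the ketone (removing the acidic C3–H and retro-oxa-Michael pathway before the organolithium step), with hydride delivered under control of the equatorial 2-aryl group to give the 2,4-cis alcohol whose temporary C4 centre is erased again in step 6.

**Step 5**
Reactants: 6 (2S,4S)-2-{3-bromo-4-[(2-methylbut-3-en-2-yl)oxy]phenyl}-7-[(2-methylbut-3-en-2-yl)oxy]chroman-4-ol; 7 methyl (2R)-oxirane-2-carboxylate (methyl (R)-glycidate)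
Product: 11 (2R)-1-{5-[(2S,4S)-4-hydroxy-7-[(2-methylbut-3-en-2-yl)oxy]chroman-2-yl]-2-[(2-methylbut-3-en-2-yl)oxy]phenyl}-3-methylbutane-2,3-diol, via aryllithium 8 (not isolated), via aryl Grignard reagent 9 (not isolated), via hydroxy ester 10 (not isolated)
Conditions: t-BuLi (3.1 equiv), THF, −78 °C; MgBr2·OEt2 (1.2 equiv), −78 to −40 °C; CuI (15 mol %), 7 (1.3 equiv), −40 to −20 °C; then MeMgBr (5 equiv), −20 °C to rt; aq NH4Cl
Reagents that add atoms: methyl (2R)-oxirane-2-carboxylate (7), COC(=O)[C@H]1CO1; methylmagnesium bromide, C[Mg]Br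
Why: Br/Li exchange and Mg transmetalation give an aryl Grignard reagent that opens the glycidic ester at its CH2 terminus under CuI catalysis (SN2 epoxide opening), and double Grignard addition then converts the ester into the dimethyl carbinol in the same pot, so the bought (R) C–O stereocentre is never touched.

**Step 6**
Reactants: 11 (2R)-1-{5-[(2S,4S)-4-hydroxy-7-[(2-methylbut-3-en-2-yl)oxy]chroman-2-yl]-2-[(2-methylbut-3-en-2-yl)oxy]phenyl}-3-methylbutane-2,3-diol
Product: 12 (2S)-2-{3-[(2R)-2,3-dihydroxy-3-methylbutyl]-4-[(2-methylbut-3-en-2-yl)oxy]phenyl}-7-[(2-methylbut-3-en-2-yl)oxy]chroman-4-one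
Conditions: MnO2 (activated, 20 equiv), CH2Cl2, rt, monitored to full conversion
Reagents that add atoms: none
Why: Chemoselective benzylic oxidation restores the flavanone carbonyl, since MnO2 oxidises the electron-rich benzylic C4 alcohol much faster than the unactivated secondary and tertiary alcohols of the side chain.

**Step 7**
Reactants: 12 (2S)-2-{3-[(2R)-2,3-dihydroxy-3-methylbutyl]-4-[(2-methylbut-3-en-2-yl)oxy]phenyl}-7-[(2-methylbut-3-en-2-yl)oxy]chroman-4-one
Product: 14 (2R)-3-methyl-1-{2-[(2-methylbut-3-en-2-yl)oxy]-5-[(2S)-7-[(2-methylbut-3-en-2-yl)oxy]-4-oxochroman-2-yl]phenyl}but-3-en-2-yl acetate, via secondary acetate 13 (not isolated)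
Conditions: Ac2O (1.1 equiv), pyridine, rt, 16 h; then SOCl2 (2 equiv), 0 °C, 30 min
Reagents that add atoms: acetic anhydride, CC(=O)OC(C)=O
Why: Selective acetylation of the secondary alcohol followed by SOCl2/pyridine dehydration of the tertiary alcohol (E2 of the chlorosulfite toward a methyl group) gives the isopropenyl group without breaking the C–O bond of the stereocentre.

**Step 8**
Reactants: 14 (2R)-3-methyl-1-{2-[(2-methylbut-3-en-2-yl)oxy]-5-[(2S)-7-[(2-methylbut-3-en-2-yl)oxy]-4-oxochroman-2-yl]phenyl}but-3-en-2-yl acetate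
Product: 15 (2S)-2-{3-[(2R)-2-hydroxy-3-methylbut-3-en-1-yl]-4-[(2-methylbut-3-en-2-yl)oxy]phenyl}-7-[(2-methylbut-3-en-2-yl)oxy]chroman-4-one
Conditions: K2CO3 (0.3 equiv), MeOH, 0 °C, short reaction time
Reagents that add atoms: none
Why: Mild base-catalysed transesterification (methanolysis) frees the allylic alcohol with retention, and is kept cold and short because the flavanone, although lacking free phenols here, can still ring-open under base.

**Step 9**
Reactants: 15 (2S)-2-{3-[(2R)-2-hydroxy-3-methylbut-3-en-1-yl]-4-[(2-methylbut-3-en-2-yl)oxy]phenyl}-7-[(2-methylbut-3-en-2-yl)oxy]chroman-4-one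
Product: 17 (2S)-7-hydroxy-2-{4-hydroxy-3-[(2R)-2-hydroxy-3-methylbut-3-en-1-yl]-5-(3-methylbut-2-en-1-yl)phenyl}-8-(3-methylbut-2-en-1-yl)chroman-4-one, via bis-dienone 16 (not isolated)
Conditions: o-xylene (degassed), 140 °C, sealed tube, 4 h
Reagents that add atoms: none
Why: Double aromatic Claisen ([3,3]-sigmatropic) rearrangement in which each 1,1-dimethylallyl ether delivers a prenyl group to its ortho carbon (the only free ortho site on ring B; C8, flanked by the two oxygens, on ring A as is usual for 7-allyloxychroman-4-ones) and tautomerisation of the dienones releases both phenols, with neither stereocentre involved.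

**Compound list**
1 | (2S)-liquiritigenin, (2S)-7-hydroxy-2-(4-hydroxyphenyl)chroman-4-one | Oc1ccc([C@@H]2CC(=O)c3ccc(O)cc3O2)cc1 | starting material
2 | tert-butyl 2-methylbut-3-en-2-yl carbonate | C=CC(C)(C)OC(=O)OC(C)(C)C | starting material
3 | (2S)-2-(4-hydroxyphenyl)-7-[(2-methylbut-3-en-2-yl)oxy]chroman-4-one | Oc1ccc([C@@H]2CC(=O)c3ccc(OC(C)(C)C=C)cc3O2)cc1 | intermediate
4 | (2S)-2-(3-bromo-4-hydroxyphenyl)-7-[(2-methylbut-3-en-2-yl)oxy]chroman-4-one | Oc1ccc([C@@H]2CC(=O)c3ccc(OC(C)(C)C=C)cc3O2)cc1Br | intermediate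
5 | (2S)-2-{3-bromo-4-[(2-methylbut-3-en-2-yl)oxy]phenyl}-7-[(2-methylbut-3-en-2-yl)oxy]chroman-4-one | C=CC(C)(C)Oc1ccc([C@@H]2CC(=O)c3ccc(OC(C)(C)C=C)cc3O2)cc1Br | intermediate
6 | (2S,4S)-2-{3-bromo-4-[(2-methylbut-3-en-2-yl)oxy]phenyl}-7-[(2-methylbut-3-en-2-yl)oxy]chroman-4-ol (2,4-cis) | C=CC(C)(C)Oc1ccc([C@@H]2C[C@H](O)c3ccc(OC(C)(C)C=C)cc3O2)cc1Br | intermediate
7 | methyl (2R)-oxirane-2-carboxylate (methyl (R)-glycidate) | COC(=O)[C@H]1CO1 | starting material
8 | aryllithium: lithium (2S,4S)-2-{3-lithio-4-[(2-methylbut-3-en-2-yl)oxy]phenyl}-7-[(2-methylbut-3-en-2-yl)oxy]chroman-4-olate (not isolated) | C=CC(C)(C)Oc1ccc([C@@H]2C[C@H](O[Li])c3ccc(OC(C)(C)C=C)cc3O2)cc1[Li] | intermediate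
9 | aryl Grignard reagent: the corresponding arylmagnesium bromide, C4 alkoxide retained (not isolated) | C=CC(C)(C)Oc1ccc([C@@H]2C[C@H](O[Li])c3ccc(OC(C)(C)C=C)cc3O2)cc1[Mg]Br | intermediate
10 | hydroxy ester: methyl (2R)-2-hydroxy-3-{5-[(2S,4S)-4-hydroxy-7-[(2-methylbut-3-en-2-yl)oxy]chroman-2-yl]-2-[(2-methylbut-3-en-2-yl)oxy]phenyl}propanoate, present as its magnesium alkoxide (not isolated) | COC(=O)[C@H](O)Cc1cc([C@@H]2C[C@H](O)c3ccc(OC(C)(C)C=C)cc3O2)ccc1OC(C)(C)C=C | intermediate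
11 | (2R)-1-{5-[(2S,4S)-4-hydroxy-7-[(2-methylbut-3-en-2-yl)oxy]chroman-2-yl]-2-[(2-methylbut-3-en-2-yl)oxy]phenyl}-3-methylbutane-2,3-diol | CC(C)(O)[C@H](O)Cc1cc([C@@H]2C[C@H](O)c3ccc(OC(C)(C)C=C)cc3O2)ccc1OC(C)(C)C=C | intermediate
12 | (2S)-2-{3-[(2R)-2,3-dihydroxy-3-methylbutyl]-4-[(2-methylbut-3-en-2-yl)oxy]phenyl}-7-[(2-methylbut-3-en-2-yl)oxy]chroman-4-one | CC(C)(O)[C@H](O)Cc1cc([C@@H]2CC(=O)c3ccc(OC(C)(C)C=C)cc3O2)ccc1OC(C)(C)C=C | intermediate
13 | secondary acetate: (2R)-3-hydroxy-3-methyl-1-{2-[(2-methylbut-3-en-2-yl)oxy]-5-[(2S)-7-[(2-methylbut-3-en-2-yl)oxy]-4-oxochroman-2-yl]phenyl}butan-2-yl acetate (not isolated) | CC(C)(O)[C@H](OC(C)=O)Cc1cc([C@@H]2CC(=O)c3ccc(OC(C)(C)C=C)cc3O2)ccc1OC(C)(C)C=C | intermediate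
14 | (2R)-3-methyl-1-{2-[(2-methylbut-3-en-2-yl)oxy]-5-[(2S)-7-[(2-methylbut-3-en-2-yl)oxy]-4-oxochroman-2-yl]phenyl}but-3-en-2-yl acetate | C=C(C)[C@H](OC(C)=O)Cc1cc([C@@H]2CC(=O)c3ccc(OC(C)(C)C=C)cc3O2)ccc1OC(C)(C)C=C | intermediate
15 | (2S)-2-{3-[(2R)-2-hydroxy-3-methylbut-3-en-1-yl]-4-[(2-methylbut-3-en-2-yl)oxy]phenyl}-7-[(2-methylbut-3-en-2-yl)oxy]chroman-4-one | C=C(C)[C@H](O)Cc1cc([C@@H]2CC(=O)c3ccc(OC(C)(C)C=C)cc3O2)ccc1OC(C)(C)C=C | intermediate
16 | bis-dienone: double [3,3] product before tautomerisation, with ring B as a 6-prenylcyclohexa-2,4-dienone and ring A as the 8-prenyl-7-oxo dienone (mixture at the two new sp3 ring carbons, not isolated) | C=C(C)[C@H](O)CC1=CC([C@@H]2CC(=O)C3=C(O2)C(CC=C(C)C)C(=O)C=C3)=CC(CC=C(C)C)C1=O | intermediate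
17 | (2S)-7-hydroxy-2-{4-hydroxy-3-[(2R)-2-hydroxy-3-methylbut-3-en-1-yl]-5-(3-methylbut-2-en-1-yl)phenyl}-8-(3-methylbut-2-en-1-yl)chroman-4-one | C=C(C)[C@H](O)Cc1cc([C@@H]2CC(=O)c3ccc(O)c(CC=C(C)C)c3O2)cc(CC=C(C)C)c1O | target

**Step count and risks**
Total steps: 9. Longest linear sequence: 9 (from 1; the route is fully linear).

The three steps most likely to fail:

Step 5 (one-pot aryl metal formation, glycidate opening, methyl addition). The aryl Grignard reagent may attack the ester carbonyl of 7 instead of the epoxide, and the ortho-metalated allyl ether is sensitive. The fallback sets out from 7 and uses the aryl Grignard reagent 9 made from 6 as before. Compound 7 is first treated with MeLi (2.1 equiv, Et2O, −78 °C) to give 2-[(2R)-oxiran-2-yl]propan-2-ol F1, in which the C–O bond of the stereocentre is untouched. F1 is deprotonated with one equivalent of MeMgBr and opened at its CH2 terminus by 9 with catalytic CuI. This gives 11 directly, where the fallback rejoins the route; the aryl nucleophile then meets only an epoxide and is never exposed to excess MeMgBr.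

Step 7 (acetylation and dehydration). Acetoxonium participation or elimination toward the acetoxy carbon could erode yield, and the acetate then needs base in step 8. The fallback sets out from 12. The secondary alcohol is silylated (TESCl, imidazole, CH2Cl2, 0 °C) to (2S)-2-{3-[(2R)-3-hydroxy-3-methyl-2-(triethylsilyloxy)butyl]-4-[(2-methylbut-3-en-2-yl)oxy]phenyl}-7-[(2-methylbut-3-en-2-yl)oxy]chroman-4-one F2. Dehydration with SOCl2/pyridine at 0 °C gives (2S)-2-{3-[(2R)-3-methyl-2-(triethylsilyloxy)but-3-en-1-yl]-4-[(2-methylbut-3-en-2-yl)oxy]phenyl}-7-[(2-methylbut-3-en-2-yl)oxy]chroman-4-one F3. HF·pyridine in THF at 0 °C removes the silyl group and returns to the route at 15, bypassing 13, 14 and the basic step 8.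

Step 9 (double Claisen). Ring A may give some C6 isomer, and tertiary allyl ethers can lose isoprene on heating. The fallback sets out from 15. Both tertiary allyl ethers are cleaved with Pd(PPh3)4 and morpholine (THF, rt) to (2S)-7-hydroxy-2-{4-hydroxy-3-[(2R)-2-hydroxy-3-methylbut-3-en-1-yl]phenyl}chroman-4-one F4. Iodination with NIS (2 equiv, DMF, 0 °C) ortho to each phenol (C8 between the two ring A oxygens, and the single free ortho site of ring B) gives (2S)-7-hydroxy-2-{4-hydroxy-3-[(2R)-2-hydroxy-3-methylbut-3-en-1-yl]-5-iodophenyl}-8-iodochroman-4-one F5. A twofold Stille coupling with tributyl(3-methylbut-2-en-1-yl)stannane (Pd(PPh3)4, DMF, 80 °C) then gives 17, where the fallback rejoins the route.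

**Further compounds**
F1 | step 5 | 2-[(2R)-oxiran-2-yl]propan-2-ol | CC(C)(O)[C@H]1CO1
F2 | step 7 | (2S)-2-{3-[(2R)-3-hydroxy-3-methyl-2-(triethylsilyloxy)butyl]-4-[(2-methylbut-3-en-2-yl)oxy]phenyl}-7-[(2-methylbut-3-en-2-yl)oxy]chroman-4-one | CC(C)(O)[C@H](O[Si](CC)(CC)CC)Cc1cc([C@@H]2CC(=O)c3ccc(OC(C)(C)C=C)cc3O2)ccc1OC(C)(C)C=C
F3 | step 7 | (2S)-2-{3-[(2R)-3-methyl-2-(triethylsilyloxy)but-3-en-1-yl]-4-[(2-methylbut-3-en-2-yl)oxy]phenyl}-7-[(2-methylbut-3-en-2-yl)oxy]chroman-4-one | C=C(C)[C@H](O[Si](CC)(CC)CC)Cc1cc([C@@H]2CC(=O)c3ccc(OC(C)(C)C=C)cc3O2)ccc1OC(C)(C)C=C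
F4 | step 9 | (2S)-7-hydroxy-2-{4-hydroxy-3-[(2R)-2-hydroxy-3-methylbut-3-en-1-yl]phenyl}chroman-4-one | C=C(C)[C@H](O)Cc1cc([C@@H]2CC(=O)c3ccc(O)cc3O2)ccc1O
F5 | step 9 | (2S)-7-hydroxy-2-{4-hydroxy-3-[(2R)-2-hydroxy-3-methylbut-3-en-1-yl]-5-iodophenyl}-8-iodochroman-4-one | C=C(C)[C@H](O)Cc1cc([C@@H]2CC(=O)c3ccc(O)c(I)c3O2)cc(I)c1O
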